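In a one-step world, starting material and reagent give product and a partner, one for one, and the flask comes to rest where they stand in a fixed balance.

all flasks: free catalyst 10 µM
- cedar: solid substrate 2.5 mM; reagent 3 mM; run made earlier
- ash: solid substrate 10 mM; reagent 3 mM; run made earlier
- alder: solid substrate 5 mM; reagent 1.5 mM; run made earlier
- flask: solid substrate 5.0 mM; reagent 3.00 mM; time 2.0 min

| run | time / s | product / % | starting material / % |
|---|---|---|---|
| cedar | 10.0 | 25.4 | 73.9 |
| cedar | 15.0 | 30.6 | 69.9 |
| cedar | 25.0 | 34.7 | 65.8 |
| cedar | 40.0 | 35.4 | 64.1 |
| cedar | 80.0 | 35.6 | 63.9 |
| ash | 10.0 | 6.8 | 25.8 |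
| ash | 15.0 | 8.3 | 26.4 |
| ash | 25.0 | 10.3 | 26.3 |
| ash | 40.0 | 10.3 | 26.2 |
| ash | 60.0 | 10.9 | 26.2 |
| ash | 80.0 | 10.5 | 25.7 |
| alder | 10.0 | 8.6 | 51.5 |
| alder | 20.0 | 12.0 | 52.4 |
| alder | 30.0 | 12.9 | 52.2 |
| alder | 50.0 | 14.0 | 51.7 |
| alder | 80.0 | 14.0 | 52.4 |

(readings scatter by 0.3 percentage points)

- solid substrate is a solid; its amount is given per volume of the solution
- at the start none of the solid substrate is in solution
- what has only dissolved of solid substrate counts as not reacted
- starting material means what is dissolved; the solid is not counted in it

- product at 2.0 min, in percent of the solid substrate charged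
- starting material at 2.0 min, in percent of the solid substrate charged

I test that picture on the cedar run. At 80.0 s, [product] is 0.890 mM, [starting material] is 1.60 mM and [reagent], reckoned one for one, is 2.11 mM. That reads 0.235 for the balance number, [product] squared over [starting material] times [reagent], the overall equilibrium constant. The alder run, with half the reagent and solid still present, reads 0.234, so I trust it.

The flask looks like the cedar run, with the same reagent but twice the solid. In cedar, product and starting material sum to 99.5% of the charge, so its solid has dissolved and [starting material] sinks as product forms. In the alder run, with solid left, [starting material] stands at 2.62 mM, and I put that into the balance number for the flask. With [reagent] as the charge less product, I get [product] = 1.09 mM, which leaves solid. By this reckoning the flask's [product] ends above cedar's because its [starting material] stands higher, yet as a share of the charge it is 21.7% product and 52.4% starting material. The flask is read at 2.0 min, later than cedar's last reading, and cedar's product reads 35.4% at 40.0 s and 35.6% at 80.0 s, so I take the flask as stopped.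

The forecast, slightly below my product, gives 21.2% and 52.1%, holding that “The flask is at equilibrium by 2 minutes”.

The flask gives 21.6% product and 52.0% starting material.

    reagent + free catalyst ⇌ catalyst intermediate A (K = 56.0 M⁻¹, k = 4.30 × 10⁵ M⁻¹ s⁻¹)
    catalyst intermediate A ⇌ by-product + catalyst intermediate B (K = 0.00270 M, k = 98.0 s⁻¹)
    starting material + catalyst intermediate B ⇌ catalyst intermediate C (K = 120 M⁻¹, k = 1.10 × 10⁶ M⁻¹ s⁻¹)
    catalyst intermediate C ⇌ free catalyst + product (K = 0.0130 M, k = 210 s⁻¹)
    solid substrate ⇌ starting material, rate k5*(cs5 - [starting material]) while solid is left; crystals form when [starting material] > cs5 (solubility = 2.60 mM, k = 3.10 s⁻¹)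

In the flask, the half-life of reagent by the forward step to catalyst intermediate A alone, the way back not counted and the other concentrations held at their charge, is 0.16 s against 2.0 min allowed, and the path from catalyst intermediate A to by-product and catalyst intermediate B has 70% of its turnover up to 2.0 min behind it at 0.200 min. Ten times the time leaves product at 21.6%. The flask's own amounts read 0.235 for the balance number. For a neighbour flask charged with 7.5 mM of reagent, the balance number gives 1.86 mM, or 37.3% of the solid charged, and that neighbour stands at 37.2%.

The runs were generated by integration from invented constants; the scatter is artificial.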